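**Plan**

1. Numbering and faces: six-membered ring C3(=C4)–C5–C6–C7–C8 with ethyl on C3, ethyl and styryl on C5, ethyl and CO2H on C6; five-membered ring C8–C9(Me)–C10(=O)–C11(Et)–C7. α is the ring face of the styryl and CO2H arms, β the face of the C5/C6 ethyl groups.
2. Enabling feature: C5 and C6 are adjacent quaternary ring carbons with cis ethyls and cis carbon arms, the imprint of 2,3-diethylmaleic anhydride, and C4–C3–C8–C7 is a butadiene unit. The retrosynthesis therefore ends in a Diels–Alder cut of C4–C5 and C6–C7.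
3. Earlier cuts, in retrosynthetic order: C6 ester to acid; C10–C11 (acyl-radical closure of the cyclopentanone); C3–ethyl (enol triflate coupling); C7–C11 and C8–C9 (radical cyclisation–allylation from an acetal tethered to a C3 oxygen); the styryl C=C (olefination of the C5 carbonyl).
4. Forward order: hex-3-yne to the anhydride; Diels–Alder closure of the six-membered ring as a meso anhydride; desymmetrising methanolysis; iodolactonisation, elimination and lactol olefination to a C3 allylic alcohol; radical step at C8/C7; C3 ethylation; the five-membered ring is closed last.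
5. Stereochemistry: C5/C6 are cis from the suprafacial cycloaddition, with absolute sense from the alkaloid-catalysed methanolysis. The C3–O bond (α, from iodolactonisation by the C5 carboxyl) is relayed to C8 by a cis 5-exo radical cyclisation and to C7 by anti trapping. C9 and C11 are set by equilibration next to the ketone.

Key step: step 2

Assumption: the sense of induction in step 3 is taken from the parent cis-cyclohex-4-ene-1,2-dicarboxylic anhydride; if the tetrasubstituted anhydride opens at the other carbonyl, the pseudo-enantiomeric catalyst (DHQ)2AQN replaces (DHQD)2AQN.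

**Route**

Step 1
Reactants: 1 hex-3-yne
Product: 3 2,3-diethylmaleic anhydride, via 2,3-diethylmaleic acid 2 (not isolated)
Conditions: Ni(acac)2(bpy) (10 mol %), Zn (3 equiv), MgBr2 (3 equiv), 4 Å MS, CO2 (1 atm), DMF, rt; then 2 M HCl
Reagents that add atoms: carbon dioxide, O=C=O
Why: Nickel-catalysed reductive double carboxylation of an internal alkyne places both carboxyl groups syn (nickelalactone, then second CO2 insertion), and the resulting (Z)-diacid 2 should close spontaneously to the five-membered anhydride on acidification.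

Step 2
Reactants: 3 2,3-diethylmaleic anhydride; 4 buta-1,3-diene
Product: 5 meso cis-1,2-diethylcyclohex-4-ene-1,2-dicarboxylic anhydride
Conditions: buta-1,3-diene (5 equiv), BHT (1 mol %), toluene, 170 °C, sealed autoclave
Reagents that add atoms: none
Why: Concerted, suprafacial [4π+2π] cycloaddition of s-cis buta-1,3-diene to the electron-poor tetrasubstituted C=C of 3 forms C4–C5 and C6–C7 together. The closest known reaction is the thermal (sealed-vessel or high-pressure) Diels–Alder addition of 2,3-dimethylmaleic anhydride to simple 1,3-dienes. The six-membered carbocycle C3–C8 is closed by intermolecular [4+2] cycloaddition, both new σ bonds ending at the two ring carbons of the dienophile. The new quaternary centres C5 and C6 are controlled by the ring-locked Z geometry of the dienophile: both bonds form on one face, so the ethyl groups and the carbonyls can only be cis. No regio-, endo/exo or facial selectivity is needed because the diene is unsubstituted and both partners are symmetric, so a single meso adduct should result. The step needs reactivity only, which the two anhydride carbonyls (low LUMO), excess unhindered diene, heat and an inhibitor of diene polymerisation should secure.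

Step 3
Reactants: 5 meso cis-1,2-diethylcyclohex-4-ene-1,2-dicarboxylic anhydride
Product: 6 (1R,2S)-1,2-diethyl-2-(methoxycarbonyl)cyclohex-4-ene-1-carboxylic acid
Conditions: (DHQD)2AQN (10 mol %), MeOH (10 equiv), Et2O, −20 °C to rt
Reagents that add atoms: methanol, CO
Why: Cinchona-alkaloid-catalysed desymmetrising alcoholysis of a meso cyclic anhydride, in which the quinuclidine nitrogen activates methanol as a general base and directs it to one enantiotopic carbonyl, so that one ring opening fixes both non-epimerisable quaternary centres (C5 acid, C6 methyl ester).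

Step 4
Reactants: 6 (1R,2S)-1,2-diethyl-2-(methoxycarbonyl)cyclohex-4-ene-1-carboxylic acid
Product: 7 iodolactone methyl 1,2-diethyl-4-iodo-7-oxo-6-oxabicyclo[3.2.1]octane-2-carboxylate (O on C3 α; I on C8 β)
Conditions: I2 (2 equiv), KI, NaHCO3 (3 equiv), THF/H2O, 0 °C to rt, dark
Reagents that add atoms: iodine, II
Why: Iodolactonisation, in which the C5 carboxylate opens the iodonium ion of the C3=C8 alkene at C3 (5-exo) to a bridged γ-lactone that can only form on the face of the C5 carboxyl (α), with iodine anti at C8 (β); the C6 ester does not compete with the carboxylate.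

Step 5
Reactants: 7 iodolactone
Product: 8 unsaturated lactone methyl 1,2-diethyl-7-oxo-6-oxabicyclo[3.2.1]oct-3-ene-2-carboxylate
Conditions: DBU (2 equiv), toluene, 90 °C
Reagents that add atoms: none
Why: E2 dehydroiodination, in which the axial C8 iodide is anti-periplanar to the α-hydrogen on C7, so the C7=C8 alkene should form and leave the C3 lactone oxygen allylic.

Step 6
Reactants: 8 unsaturated lactone
Product: 9 lactol methyl 1,2-diethyl-7-hydroxy-6-oxabicyclo[3.2.1]oct-3-ene-2-carboxylate
Conditions: DIBAL-H (1.05 equiv), CH2Cl2, −78 °C; Rochelle salt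
Reagents that add atoms: none
Why: Partial DIBAL-H reduction of a lactone to the lactol at low temperature, where the strained bridged lactone should react before the methyl ester that sits between two quaternary carbons.

Step 7
Reactants: 9 lactol
Product: 11 allylic alcohol methyl 1,6-diethyl-4-hydroxy-6-[(E)-2-phenylethenyl]cyclohex-2-ene-1-carboxylate (C3–OH α), via ring-opened hydroxy aldehyde 10 (not isolated)
Conditions: PhCH2P(O)(OEt)2 (2.5 equiv), NaH (3.5 equiv), 15-crown-5 (cat.), THF, 0 °C to rt
Reagents that add atoms: diethyl benzylphosphonate, CCOP(=O)(Cc1ccccc1)OCC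
Why: Horner–Wadsworth–Emmons olefination of a lactol through its open aldehyde form 10, in which the benzylphosphonate anion should give the (E)-styryl alkene and ring opening releases the C3 hydroxyl with its α configuration unchanged.

Step 8
Reactants: 11 allylic alcohol
Product: 12 bromoacetal methyl 4-(2-bromo-1-ethoxypropoxy)-1,6-diethyl-6-[(E)-2-phenylethenyl]cyclohex-2-ene-1-carboxylate
Conditions: ethyl prop-1-enyl ether (3 equiv), NBS (1.2 equiv), CH2Cl2, −40 to 0 °C
Reagents that add atoms: ethyl prop-1-enyl ether, CCOC=CC; N-bromosuccinimide, O=C1CCC(=O)N1Br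
Why: Alkoxybromination of an enol ether (haloacetal formation), in which the C3 alcohol captures the bromo-oxocarbenium ion and so tethers a secondary bromide to the α oxygen on C3; the two new acetal-chain centres are inconsequential.

Step 9
Reactants: 12 bromoacetal
Product: 13 allyl acetal methyl 2-ethoxy-5,6-diethyl-3-methyl-6-[(E)-2-phenylethenyl]-4-(prop-2-en-1-yl)octahydro-1-benzofuran-5-carboxylate
Conditions: allyltributylstannane (4 equiv), AIBN (0.2 equiv in portions), benzene, 80 °C
Reagents that add atoms: allyltributylstannane, C=CC[Sn](CCCC)(CCCC)CCCC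
Why: Ueno–Stork radical cyclisation with Keck allylation as the chain-carrying termination, in which the acetal-bound radical closes 5-exo-trig onto C8 and can only give the cis-fused tetrahydrofuran (C9 on the α face fixed by the C3 oxygen), and the resulting C7 radical is allylated anti to that new C8 substituent (β face), which sets the trans C7/C8 relationship.

Step 10
Reactants: 13 allyl acetal
Product: 14 propenyl acetal methyl 2-ethoxy-5,6-diethyl-3-methyl-6-[(E)-2-phenylethenyl]-4-[(E)-prop-1-en-1-yl]octahydro-1-benzofuran-5-carboxylate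
Conditions: RuHCl(CO)(PPh3)3 (5 mol %), toluene, 80 °C
Reagents that add atoms: none
Why: Ruthenium-hydride-catalysed alkene isomerisation (hydrometalation/β-hydride elimination) moves the terminal double bond next to C7, so that the future C11 carries a two-carbon residue; no stereocentre is touched and the E/Z ratio is irrelevant.

Step 11
Reactants: 14 propenyl acetal
Product: 16 lactone methyl 5,6-diethyl-3-methyl-2-oxo-6-[(E)-2-phenylethenyl]-4-[(E)-prop-1-en-1-yl]octahydro-1-benzofuran-5-carboxylate, via lactol 15 (not isolated)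
Conditions: CrO3, aq. H2SO4, acetone, 0 °C
Reagents that add atoms: water, O
Why: Jones oxidation of a cyclic mixed acetal, in which acid hydrolysis to lactol 15 and chromium(VI) oxidation should give the γ-lactone and bring C10 to the acyl oxidation level without affecting the alkenes.

Step 12
Reactants: 16 lactone
Product: 17 hydroxy Weinreb amide methyl 1,6-diethyl-4-hydroxy-3-{1-[methoxy(methyl)amino]-1-oxopropan-2-yl}-6-[(E)-2-phenylethenyl]-2-[(E)-prop-1-en-1-yl]cyclohexane-1-carboxylate
Conditions: MeNHOMe·HCl (3 equiv), AlMe3 (3 equiv), CH2Cl2, 0 °C to rt; Rochelle salt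
Reagents that add atoms: N,O-dimethylhydroxylamine hydrochloride, CNOC.Cl
Why: Weinreb aminolysis of a lactone by the aluminium amide opens the γ-lactone and frees the C3 hydroxyl, while the C6 ester between two quaternary carbons should remain untouched.

Step 13
Reactants: 17 hydroxy Weinreb amide
Product: 18 keto Weinreb amide methyl 1,6-diethyl-3-{1-[methoxy(methyl)amino]-1-oxopropan-2-yl}-4-oxo-6-[(E)-2-phenylethenyl]-2-[(E)-prop-1-en-1-yl]cyclohexane-1-carboxylate
Conditions: Dess–Martin periodinane (1.5 equiv), pyridine (3 equiv), CH2Cl2, 0 °C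
Reagents that add atoms: none
Why: Dess–Martin oxidation of the secondary C3 alcohol gives the ketone under mild conditions and removes the possibility of relactonisation; the C8 centre next to the new ketone already has the thermodynamically preferred trans relationship to C7.

Step 14
Reactants: 18 keto Weinreb amide
Product: 20 enol triflate methyl 1,6-diethyl-3-{1-[methoxy(methyl)amino]-1-oxopropan-2-yl}-6-[(E)-2-phenylethenyl]-2-[(E)-prop-1-en-1-yl]-4-(trifluoromethanesulfonyloxy)cyclohex-4-ene-1-carboxylate, via potassium enolate 19 (not isolated)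
Conditions: KHMDS (1.1 equiv), THF, −78 °C; then PhNTf2 (1.2 equiv), −78 to 0 °C
Reagents that add atoms: N-phenylbis(trifluoromethanesulfonimide), O=S(=O)(N(c1ccccc1)S(=O)(=O)C(F)(F)F)C(F)(F)F
Why: Kinetic enolisation and O-triflation, in which the hindered base should remove a C4 methylene proton in preference to the C8 methine or the amide α-proton, and the triflimide traps enolate 19 as the C3=C4 enol triflate.

Step 15
Reactants: 20 enol triflate
Product: 21 ethyl alkene methyl 1,4,6-triethyl-3-{1-[methoxy(methyl)amino]-1-oxopropan-2-yl}-6-[(E)-2-phenylethenyl]-2-[(E)-prop-1-en-1-yl]cyclohex-4-ene-1-carboxylate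
Conditions: Et2Zn (2 equiv), Pd(dppf)Cl2 (5 mol %), THF, 50 °C
Reagents that add atoms: diethylzinc, CC[Zn]CC
Why: Negishi cross-coupling of the enol triflate installs the C3 ethyl group at the fixed C3=C4 position; the bidentate ligand should favour reductive elimination over β-hydride elimination, and the organozinc spares amide and ester.

Step 16
Reactants: 21 ethyl alkene
Product: 22 aldehyde methyl 1,4,6-triethyl-3-(1-oxopropan-2-yl)-6-[(E)-2-phenylethenyl]-2-[(E)-prop-1-en-1-yl]cyclohex-4-ene-1-carboxylate
Conditions: DIBAL-H (1.3 equiv), THF, −78 °C; Rochelle salt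
Reagents that add atoms: none
Why: DIBAL-H reduction of a Weinreb amide stops at the aldehyde through the chelated tetrahedral intermediate, and the C6 ester flanked by quaternary carbons should be far slower.

Step 17
Reactants: 22 aldehyde
Product: 24 methyl ester of the target methyl 3,4,5,7-tetraethyl-1-methyl-2-oxo-5-[(E)-2-phenylethenyl]-2,3,3a,4,5,7a-hexahydro-1H-indene-4-carboxylate, via C9/C11 epimer mixture 23 (not isolated)
Conditions: tert-dodecanethiol (0.3 equiv), AIBN (0.3 equiv in portions), PhCl, 85 °C; then NaOMe (0.2 equiv), MeOH, rt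
Reagents that add atoms: none
Why: Thiol-catalysed radical hydroacylation (polarity-reversal catalysis), in which the acyl radical at C10 adds 5-exo-trig to C11 of the propenyl group and the new radical is reduced by the thiol to give the trans-fused cyclopentanone with ethyl on C11 and methyl on C9; methoxide then equilibrates both ketone α-centres to the arrangement with each alkyl trans to the neighbouring ring-fusion substituent.

Step 18
Reactants: 24 methyl ester of the target
Product: 26 target acid 3,4,5,7-tetraethyl-1-methyl-2-oxo-5-[(E)-2-phenylethenyl]-2,3,3a,4,5,7a-hexahydro-1H-indene-4-carboxylic acid, via lithium carboxylate 25 (not isolated)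
Conditions: LiI (10 equiv), pyridine, 115 °C; then 1 M HCl
Reagents that add atoms: none
Why: SN2 dealkylation of the methyl ester by iodide (Krapcho-type cleavage) attacks the unhindered methyl carbon and not the blocked carbonyl, so the acid between two quaternary carbons is released without affecting ketone or alkenes, and any epimerisation α to the ketone returns to the same thermodynamic isomer.

**Compound list**

1 | hex-3-yne | CCC#CCC | starting material
2 | 2,3-diethylmaleic acid, (Z)-2,3-diethylbut-2-enedioic acid | CC/C(=C(\CC)C(=O)O)C(=O)O | intermediate (not isolated)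
3 | 2,3-diethylmaleic anhydride | CCC1=C(CC)C(=O)OC1=O | intermediate
4 | buta-1,3-diene | C=CC=C | starting material
5 | meso cis-1,2-diethylcyclohex-4-ene-1,2-dicarboxylic anhydride | CC[C@]12CC=CC[C@@]1(CC)C(=O)OC2=O | intermediate
6 | (1R,2S)-1,2-diethyl-2-(methoxycarbonyl)cyclohex-4-ene-1-carboxylic acid (C5 acid, C6 methyl ester) | C1=CC[C@](C(=O)O)(CC)[C@@](CC)(C(=O)OC)C1 | intermediate
7 | methyl 1,2-diethyl-4-iodo-7-oxo-6-oxabicyclo[3.2.1]octane-2-carboxylate (lactone O on C3 α, I on C8 β) | [C@@H]12C[C@@](CC)(C(=O)O1)[C@@](CC)(C(=O)OC)C[C@@H]2I | intermediate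
8 | methyl 1,2-diethyl-7-oxo-6-oxabicyclo[3.2.1]oct-3-ene-2-carboxylate (C7=C8) | [C@@H]12C[C@@](CC)(C(=O)O1)[C@@](CC)(C(=O)OC)C=C2 | intermediate
9 | methyl 1,2-diethyl-7-hydroxy-6-oxabicyclo[3.2.1]oct-3-ene-2-carboxylate (lactol, both anomers) | [C@@H]12C[C@@](CC)(C(O)O1)[C@@](CC)(C(=O)OC)C=C2 | intermediate
10 | methyl 1,6-diethyl-6-formyl-4-hydroxycyclohex-2-ene-1-carboxylate (C3–OH α) | O[C@H]1C[C@](C=O)(CC)[C@@](CC)(C(=O)OC)C=C1 | intermediate (not isolated)
11 | methyl 1,6-diethyl-4-hydroxy-6-[(E)-2-phenylethenyl]cyclohex-2-ene-1-carboxylate (C3–OH α) | O[C@H]1C[C@](/C=C/c2ccccc2)(CC)[C@@](CC)(C(=O)OC)C=C1 | intermediate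
12 | methyl 4-(2-bromo-1-ethoxypropoxy)-1,6-diethyl-6-[(E)-2-phenylethenyl]cyclohex-2-ene-1-carboxylate (epimers in the acetal chain) | CC(Br)C(OCC)O[C@H]1C[C@](/C=C/c2ccccc2)(CC)[C@@](CC)(C(=O)OC)C=C1 | intermediate
13 | methyl 2-ethoxy-5,6-diethyl-3-methyl-6-[(E)-2-phenylethenyl]-4-(prop-2-en-1-yl)octahydro-1-benzofuran-5-carboxylate (cis-fused on the α face, C7 allyl β; C9 and C10 epimers) | [C@H]12C[C@](/C=C/c3ccccc3)(CC)[C@@](CC)(C(=O)OC)[C@H](CC=C)[C@H]1C(C)C(OCC)O2 | intermediate
14 | methyl 2-ethoxy-5,6-diethyl-3-methyl-6-[(E)-2-phenylethenyl]-4-[(E)-prop-1-en-1-yl]octahydro-1-benzofuran-5-carboxylate (C9 and C10 epimers) | [C@H]12C[C@](/C=C/c3ccccc3)(CC)[C@@](CC)(C(=O)OC)[C@H](/C=C/C)[C@H]1C(C)C(OCC)O2 | intermediate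
15 | methyl 5,6-diethyl-2-hydroxy-3-methyl-6-[(E)-2-phenylethenyl]-4-[(E)-prop-1-en-1-yl]octahydro-1-benzofuran-5-carboxylate (lactol) | [C@H]12C[C@](/C=C/c3ccccc3)(CC)[C@@](CC)(C(=O)OC)[C@H](/C=C/C)[C@H]1C(C)C(O)O2 | intermediate (not isolated)
16 | methyl 5,6-diethyl-3-methyl-2-oxo-6-[(E)-2-phenylethenyl]-4-[(E)-prop-1-en-1-yl]octahydro-1-benzofuran-5-carboxylate (C9 epimers) | [C@H]12C[C@](/C=C/c3ccccc3)(CC)[C@@](CC)(C(=O)OC)[C@H](/C=C/C)[C@H]1C(C)C(=O)O2 | intermediate
17 | methyl 1,6-diethyl-4-hydroxy-3-{1-[methoxy(methyl)amino]-1-oxopropan-2-yl}-6-[(E)-2-phenylethenyl]-2-[(E)-prop-1-en-1-yl]cyclohexane-1-carboxylate (C3–OH α, C8 arm α, C7 propenyl β; C9 epimers) | O[C@H]1C[C@](/C=C/c2ccccc2)(CC)[C@@](CC)(C(=O)OC)[C@H](/C=C/C)[C@H]1C(C)C(=O)N(C)OC | intermediate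
18 | methyl 1,6-diethyl-3-{1-[methoxy(methyl)amino]-1-oxopropan-2-yl}-4-oxo-6-[(E)-2-phenylethenyl]-2-[(E)-prop-1-en-1-yl]cyclohexane-1-carboxylate (C9 epimers) | O=C1C[C@](/C=C/c2ccccc2)(CC)[C@@](CC)(C(=O)OC)[C@H](/C=C/C)[C@H]1C(C)C(=O)N(C)OC | intermediate
19 | potassium enolate of 18 (C3–O−, C3=C4) | [K+].[O-]C1=C[C@](/C=C/c2ccccc2)(CC)[C@@](CC)(C(=O)OC)[C@H](/C=C/C)[C@H]1C(C)C(=O)N(C)OC | intermediate (not isolated)
20 | methyl 1,6-diethyl-3-{1-[methoxy(methyl)amino]-1-oxopropan-2-yl}-6-[(E)-2-phenylethenyl]-2-[(E)-prop-1-en-1-yl]-4-(trifluoromethanesulfonyloxy)cyclohex-4-ene-1-carboxylate (C9 epimers) | O=S(=O)(OC1=C[C@](/C=C/c2ccccc2)(CC)[C@@](CC)(C(=O)OC)[C@H](/C=C/C)[C@H]1C(C)C(=O)N(C)OC)C(F)(F)F | intermediate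
21 | methyl 1,4,6-triethyl-3-{1-[methoxy(methyl)amino]-1-oxopropan-2-yl}-6-[(E)-2-phenylethenyl]-2-[(E)-prop-1-en-1-yl]cyclohex-4-ene-1-carboxylate (C9 epimers) | CCC1=C[C@](/C=C/c2ccccc2)(CC)[C@@](CC)(C(=O)OC)[C@H](/C=C/C)[C@H]1C(C)C(=O)N(C)OC | intermediate
22 | methyl 1,4,6-triethyl-3-(1-oxopropan-2-yl)-6-[(E)-2-phenylethenyl]-2-[(E)-prop-1-en-1-yl]cyclohex-4-ene-1-carboxylate (C9 epimers) | CCC1=C[C@](/C=C/c2ccccc2)(CC)[C@@](CC)(C(=O)OC)[C@H](/C=C/C)[C@H]1C(C)C=O | intermediate
23 | methyl 3,4,5,7-tetraethyl-1-methyl-2-oxo-5-[(E)-2-phenylethenyl]-2,3,3a,4,5,7a-hexahydro-1H-indene-4-carboxylate, mixture of C9/C11 epimers (trans ring fusion) | CCC1=C[C@](/C=C/c2ccccc2)(CC)[C@@](CC)(C(=O)OC)[C@H]2[C@H]1C(C)C(=O)C2CC | intermediate (not isolated)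
24 | methyl ester of the target, all-trans cyclopentanone | CCC1=C[C@](/C=C/c2ccccc2)(CC)[C@@](CC)(C(=O)OC)[C@H]2[C@H]1[C@@H](C)C(=O)[C@@H]2CC | intermediate
25 | lithium carboxylate of the target | CCC1=C[C@](/C=C/c2ccccc2)(CC)[C@@](CC)(C(=O)[O-])[C@H]2[C@H]1[C@@H](C)C(=O)[C@@H]2CC.[Li+] | intermediate (not isolated)
26 | CNP0420507.1, 3,4,5,7-tetraethyl-1-methyl-2-oxo-5-[(E)-2-phenylethenyl]-2,3,3a,4,5,7a-hexahydro-1H-indene-4-carboxylic acid (C5 styryl α, C6 CO2H α, C7–H α, C8–H β, C9 methyl cis to C8–H, C11 ethyl cis to C7–H) | CCC1=C[C@](/C=C/c2ccccc2)(CC)[C@@](CC)(C(=O)O)[C@H]2[C@H]1[C@@H](C)C(=O)[C@@H]2CC | target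

**Step count**

Total: 18 steps. Longest linear sequence: 18 steps (1 to 26).

**Steps most likely to fail**

Step 3. The alcoholysis may stall or lose face selectivity because both carbonyls of 5 are flanked by quaternary carbons. Fallback (resolution in place of asymmetric catalysis), from 5 back to 6: sodium methoxide in methanol should open 5 without selectivity to the racemic half-ester, that is 6 together with its enantiomer (1S,2R)-1,2-diethyl-2-(methoxycarbonyl)cyclohex-4-ene-1-carboxylic acid F1. Crystallisation with enantiopure 1-phenylethylamine (whichever enantiomer gives the less soluble salt of 6) should give the 1-phenylethylammonium salt of 6 F2. Acidification of this salt returns 6.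

Step 9. The chain may be diverted by allylation of the acetal radical before ring closure, by slow capture of the congested C7 radical, or by capture on the α face. Fallback (ionic conjugate addition–alkylation in place of the radical relay), from 11 back to 21: Dess–Martin oxidation of 11 gives the enone methyl 1,6-diethyl-4-oxo-6-[(E)-2-phenylethenyl]cyclohex-2-ene-1-carboxylate F3. Copper-catalysed conjugate addition of (E)-prop-1-enylmagnesium bromide (CuBr·SMe2, chiral ferrocenyl diphosphine) follows, with the ligand enantiomer chosen for attack on the β face of C7 because the C5/C6 substituents alone are not expected to bias that face. Alkylation of the enolate in the same flask with 2-bromo-N-methoxy-N-methylacetamide (DMPU), anti to the new C7 group, should give the keto amide methyl 1,6-diethyl-3-{2-[methoxy(methyl)amino]-2-oxoethyl}-4-oxo-6-[(E)-2-phenylethenyl]-2-[(E)-prop-1-en-1-yl]cyclohexane-1-carboxylate F4. Kinetic triflation (KHMDS, PhNTf2) gives the enol triflate methyl 1,6-diethyl-3-{2-[methoxy(methyl)amino]-2-oxoethyl}-6-[(E)-2-phenylethenyl]-2-[(E)-prop-1-en-1-yl]-4-(trifluoromethanesulfonyloxy)cyclohex-4-ene-1-carboxylate F5. Negishi ethylation (Et2Zn, Pd(dppf)Cl2) gives the amide methyl 1,4,6-triethyl-3-{2-[methoxy(methyl)amino]-2-oxoethyl}-6-[(E)-2-phenylethenyl]-2-[(E)-prop-1-en-1-yl]cyclohex-4-ene-1-carboxylate F6. α-Methylation of the Weinreb amide (LDA, MeI, −78 °C) rejoins the route at 21.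

Step 17. The α-branched acyl radical may lose carbon monoxide, the thiol may add to the alkenes, or closure to the trans-fused ring may be too slow. Fallback (reductive ketyl–olefin coupling and reoxidation in place of redox-neutral hydroacylation), from 22 back to 23: SmI2 (2.5 equiv), HMPA and t-BuOH in THF should close the ring by 5-exo attack of the ketyl radical on the propenyl group, giving the cyclopentanol methyl 3,4,5,7-tetraethyl-2-hydroxy-1-methyl-5-[(E)-2-phenylethenyl]-2,3,3a,4,5,7a-hexahydro-1H-indene-4-carboxylate F7. Dess–Martin oxidation gives 23, which is equilibrated with methoxide to 24 as in step 17.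

**Further compounds**

F1 | step 3 | (1S,2R)-1,2-diethyl-2-(methoxycarbonyl)cyclohex-4-ene-1-carboxylic acid (enantiomer of 6) | C1=CC[C@@](C(=O)O)(CC)[C@](CC)(C(=O)OC)C1
F2 | step 3 | 1-phenylethylammonium salt of 6 (amine stereocentre left unspecified in the SMILES) | C1=CC[C@](C(=O)[O-])(CC)[C@@](CC)(C(=O)OC)C1.CC([NH3+])c1ccccc1
F3 | step 9 | methyl 1,6-diethyl-4-oxo-6-[(E)-2-phenylethenyl]cyclohex-2-ene-1-carboxylate | O=C1C[C@](/C=C/c2ccccc2)(CC)[C@@](CC)(C(=O)OC)C=C1
F4 | step 9 | methyl 1,6-diethyl-3-{2-[methoxy(methyl)amino]-2-oxoethyl}-4-oxo-6-[(E)-2-phenylethenyl]-2-[(E)-prop-1-en-1-yl]cyclohexane-1-carboxylate | O=C1C[C@](/C=C/c2ccccc2)(CC)[C@@](CC)(C(=O)OC)[C@H](/C=C/C)[C@H]1CC(=O)N(C)OC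
F5 | step 9 | methyl 1,6-diethyl-3-{2-[methoxy(methyl)amino]-2-oxoethyl}-6-[(E)-2-phenylethenyl]-2-[(E)-prop-1-en-1-yl]-4-(trifluoromethanesulfonyloxy)cyclohex-4-ene-1-carboxylate | O=S(=O)(OC1=C[C@](/C=C/c2ccccc2)(CC)[C@@](CC)(C(=O)OC)[C@H](/C=C/C)[C@H]1CC(=O)N(C)OC)C(F)(F)F
F6 | step 9 | methyl 1,4,6-triethyl-3-{2-[methoxy(methyl)amino]-2-oxoethyl}-6-[(E)-2-phenylethenyl]-2-[(E)-prop-1-en-1-yl]cyclohex-4-ene-1-carboxylate | CCC1=C[C@](/C=C/c2ccccc2)(CC)[C@@](CC)(C(=O)OC)[C@H](/C=C/C)[C@H]1CC(=O)N(C)OC
F7 | step 17 | methyl 3,4,5,7-tetraethyl-2-hydroxy-1-methyl-5-[(E)-2-phenylethenyl]-2,3,3a,4,5,7a-hexahydro-1H-indene-4-carboxylate (C9, C10, C11 epimers) | CCC1=C[C@](/C=C/c2ccccc2)(CC)[C@@](CC)(C(=O)OC)[C@H]2[C@H]1C(C)C(O)C2CC
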